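Readings and results were generated by integration with made-up constants, noise included.

| flask | D | temperature | remark | time |
|---|---|---|---|---|
| violet | 0.032 M | −45 °C | run made earlier |  |
| red | 0.055 M | −25 °C | run made earlier |  |
| teal | 0.090 M | −45 °C | run made earlier |  |
| alder | 0.030 M |  | at −10 °C throughout | 5.0 h |
| birch | 0.10 M |  | at −40 °C until 1.5 h, from then on at −10 °C | 5.0 h |

| run | time / h | Z / % |
|---|---|---|
| violet | 0.667 | 0 |
| violet | 2.00 | 2 |
| violet | 3.00 | 3 |
| violet | 5.00 | 4 |
| red | 0.667 | 16 |
| red | 1.33 | 20 |
| red | 2.00 | 20 |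
| red | 2.50 | 18 |
| teal | 0.667 | 1 |
| teal | 2.00 | 1 |
| teal | 3.00 | 4 |
| teal | 5.00 | 5 |

(scatter of a reading: 1.5 percentage points)

- which of the two ends with the higher amount of Z, in percent of the D charged ("neither" if they lie within 2 percentage points) (alder / birch / neither)
- Z at the end, in percent of the D charged, alder
- Z at the end, in percent of the D charged, birch

- the numbers in the tables scatter with a standard deviation of 1.5 percentage points
- candidate steps: G -> Q; E <-> L; D -> E; Q -> X; Z <-> X; Q -> Z; D -> G

The easy step first: violet and teal, both at −45 °C, end with Z at 4% and 5% although [D] was 0.032 M and 0.090 M, so within the scatter we reckon the percent of Z by time and temperature and set [D] aside. The red run reads 20% at 1.33 h, then 20% and 18%. We call the stand, the percent of Z once its rise is over, the mean of the red readings from 1.33 h on: 19.3%. Z per hour at the first red reading is 30.0 times that over the violet run. Because −10 °C lies more than half as far above −25 °C as −25 °C lies above −45 °C, we take the square root of that factor as a cautious speed-up. The rise then needs about 0.243 h at −10 °C, which is short against birch's 3.50 h there and alder's 5.0 h, so we expect the two flasks to end alike.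

For a low estimate, not a strict bound: if the red slide is real and Z goes one way to X, the loss is 0.0901 h⁻¹, and with that speed-up alder keeps about 1.64%. From above we have the charge, 100%, since the runs give Z and no other species. But the slide is 2 percentage points against a scatter of 1.5 points per reading, and Z ⇌ X is listed as two-way, so the stand may be a balance (thermodynamic control). We commit to about 19.3% in both flasks.

The forecast says neither, with 7% for alder and 8% for birch: Z “should have fallen towards a low level or the Z/X equilibrium”. Both numbers lie inside the bracket, below our stand.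

The simulation gives neither: alder 26.2%, birch 26.2%.

    G → Q (k = 0.00450 min⁻¹, Ea = 68.0 kJ mol⁻¹)
    E ⇌ L (K = 1.00, k = 0.00720 min⁻¹, Ea = 76.0 kJ mol⁻¹, ΔH = −36.0 kJ mol⁻¹)
    D → E (k = 0.0120 min⁻¹, Ea = 66.0 kJ mol⁻¹)
    Q → X (k = 9.90 × 10⁻⁴ min⁻¹, Ea = 76.0 kJ mol⁻¹)
    Z ⇌ X (K = 2.00, k = 0.0240 min⁻¹, Ea = 79.0 kJ mol⁻¹, ΔH = −50.0 kJ mol⁻¹)
    Q → Z (k = 0.130 min⁻¹, Ea = 76.0 kJ mol⁻¹)
    D → G (k = 0.00490 min⁻¹, Ea = 66.0 kJ mol⁻¹)
    (constants at −40 °C)

Both flasks end 6.9 points above the stand, and alder reads 26.2% at 2.50 h and 26.2% at 50.0 h. The neighbour is a flask like alder kept at −25 °C, the red temperature, where 5.0 h is long against the rise of 1.33 h read in the red run, so the same reckoning gives the stand, 19.3%. That neighbour ends with Z at 20.4% and X at 8.58%.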